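The ten-membered ring is never closed: adding a C4–C9 bond to the germacrane ring gives a cis-decalin whose ring A (C1–C4, C9, C10) is (S)-carvone and whose ring B (C4–C9) is built on it by aldol and pinacol bond formation. The route rests on cutting that bond again. In one operation the Grob fragmentation of the C9 alkoxide with the anti-periplanar C5 mesylate releases the ten-membered ring, the C9 carbonyl and the Z C4=C5 alkene; it exploits the transannular C4/C9 pair, the oxygen on C9 and the methyl-bearing Z alkene at C4–C5. The precursor is a cis-fused decalin with a free tertiary C9 hydroxyl, an equatorial C5 mesylate and all other oxygens masked.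

Key step: step 15

Remark: germacrane numbering is used (ring C1–C10, C14 on C10, C15 on C4, lactone carbons C11–C13); read from the SMILES the target is 3S,6R,7R,8S,9R with a (2R,3R)-epoxy ester, i.e. a cis-fused lactone (H6 and H7 syn) and an anti C8/C9 oxygen pair, and in step 10 the carbonyl oxygen of the new acetate is assumed to come from the methoxy group (loss of methyl acetate).

Step 1
Reactants: 1 but-2-yne-1,4-diol
Product: 2 4-(4-methoxybenzyloxy)but-2-yn-1-ol
Conditions: 1 (4 equiv), NaH (1 equiv), 4-MeOC6H4CH2Cl (1 equiv), THF/DMF, 0 °C to rt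
Reagents that add atoms: 4-methoxybenzyl chloride, COc1ccc(CCl)cc1
Why: Williamson etherification of a cheap symmetrical diol used in excess, so the mono-ether should be the main product.

Step 2
Reactants: 2 4-(4-methoxybenzyloxy)but-2-yn-1-ol
Product: 3 (E)-4-(4-methoxybenzyloxy)but-2-en-1-ol
Conditions: LiAlH4, THF, 0 °C to rt
Reagents that add atoms: none
Why: Alkoxide-directed trans-hydroalumination of the propargylic alcohol should give only the E-allylic alcohol, and the low temperature avoids loss of the ether oxygen to an allene.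

Step 3
Reactants: 3 (E)-4-(4-methoxybenzyloxy)but-2-en-1-ol
Product: 4 [(2R,3R)-3-(4-methoxybenzyloxymethyl)oxiran-2-yl]methanol
Conditions: Ti(OiPr)4 (10 mol %), D-(−)-diisopropyl tartrate (12 mol %), t-BuOOH, 4 Å molecular sieves (zeolite NaA, NaAlSiO4), CH2Cl2, −20 °C
Reagents that add atoms: tert-butyl hydroperoxide, CC(C)(C)OO
Why: Sharpless asymmetric epoxidation, in which the unnatural tartrate turns E-allylic alcohols into (2R,3R)-epoxy alcohols (mirror image of the 2S,3S series of the natural ligand), which sets C6.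

Step 4
Reactants: 4 [(2R,3R)-3-(4-methoxybenzyloxymethyl)oxiran-2-yl]methanol; 5 trimethylsilylacetylene
Product: 8 (2S,3S)-3-(4-methoxybenzyloxymethyl)-5-trimethylsilylpent-4-yne-1,2-diol, via lithium (trimethylsilyl)acetylide 6 (not isolated), via diethyl[(trimethylsilyl)ethynyl]alane 7 (not isolated)
Conditions: 5, n-BuLi, toluene, 0 °C; Et2AlCl; then 4, 0 °C to rt; aq. potassium sodium tartrate
Reagents that add atoms: none
Why: The aluminium alkoxide of a 2,3-epoxy alcohol directs the alkynylalane to C3 with inversion (known C3-selective opening), so the trans-epoxide gives the erythro O6/C7-alkynyl pair and sets C7.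

Step 5
Reactants: 8 (2S,3S)-3-(4-methoxybenzyloxymethyl)-5-trimethylsilylpent-4-yne-1,2-diol
Product: 9 bis(triethylsilyl) ether of 8
Conditions: Et3SiCl (2.4 equiv), imidazole, DMF, 0 °C to rt
Reagents that add atoms: chlorotriethylsilane, CC[Si](Cl)(CC)CC
Why: Routine silylation of both hydroxyls.

Step 6
Reactants: 9 bis(triethylsilyl) ether of 8
Product: 10 (2S,3S)-3-(4-methoxybenzyloxymethyl)-2-triethylsilyloxy-5-trimethylsilylpent-4-ynal (C5–C8 aldehyde)
Conditions: (COCl)2, DMSO, CH2Cl2, −78 to −30 °C; Et3N, −78 to 0 °C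
Reagents that add atoms: none
Why: Under Swern conditions a primary triethylsilyl ether is cleaved by the chlorosulfonium salt and oxidised in the same flask while the secondary one survives, so the α-silyloxy aldehyde forms directly.

Step 7
Reactants: 11 (S)-(+)-carvone
Product: 13 (5S)-6-methylcarvone (C6 epimers; trans shown), via carvone lithium enolate 12 (not isolated)
Conditions: LiN(iPr)2, THF, −78 °C; MeI, −78 to 0 °C
Reagents that add atoms: iodomethane, CI
Why: Kinetic α′-deprotonation of the enone and C-methylation; the new centre is planarised again in step 8, so its configuration does not matter.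

Step 8
Reactants: 13 (5S)-6-methylcarvone; 10 C5–C8 aldehyde
Product: 15 C4–C5 aldol adduct (C5 hydroxyl; O6 SiEt3; O8 4-methoxybenzyl; C3 isopropenyl), via 6-methylcarvone lithium enolate 14 (not isolated)
Conditions: LiN(iPr)2, THF, −78 °C; 10, −78 °C; AcOH quench at −78 °C
Reagents that add atoms: none
Why: Aldol addition of the tetrasubstituted enolate: the aldehyde enters anti to the neighbouring C3 isopropenyl group (sets C4), the chair Zimmerman–Traxler transition state of the ring (E) enolate with the aldehyde chain equatorial sets C5 relative to C4, and Felkin–Anh/Cornforth attack anti to the C6 silyloxy group is matched with both, so the 5,6-anti isomer needed later should dominate.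

Step 9
Reactants: 15 C4–C5 aldol adduct
Product: 16 C5 mesylate
Conditions: MsCl, Et3N, CH2Cl2, 0 °C
Reagents that add atoms: methanesulfonyl chloride, CS(=O)(=O)Cl
Why: Sulfonylation through sulfene works on hindered secondary alcohols, leaves the C5–O bond (configuration) untouched and blocks retro-aldol cleavage.

Step 10
Reactants: 16 C5 mesylate
Product: 19 C3 acetate of the mesyloxy enone, via C3 methoxy hydroperoxide 17 (not isolated), via C3 peroxyacetate 18 (not isolated)
Conditions: O3, CH2Cl2/MeOH, NaHCO3, −78 °C; N2 purge; then Ac2O, Et3N, DMAP (cat.), CH2Cl2, 0 to 40 °C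
Reagents that add atoms: ozone, [O-][O+]=O; methanol, CO
Why: Ozone should cleave only the electron-rich 1,1-disubstituted alkene (enone alkene, silylalkyne and anisyl ring react far more slowly), methanol traps the carbonyl oxide, and the peroxyacetate undergoes Criegee rearrangement with migration of C3 to oxygen with retention, giving the C3 acetate of the target.

Step 11
Reactants: 19 C3 acetate of the mesyloxy enone
Product: 20 C8 primary alcohol
Conditions: DDQ, CH2Cl2/aq. NaH2PO4–Na2HPO4 buffer (pH 7), 0 °C
Reagents that add atoms: none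
Why: Oxidative cleavage of the 4-methoxybenzyl ether through its benzylic cation under buffered conditions that spare silyl ethers, mesylate and acetate.

Step 12
Reactants: 20 C8 primary alcohol
Product: 21 C8 aldehyde (1,6-keto aldehyde)
Conditions: Dess–Martin periodinane, NaHCO3, CH2Cl2, 0 °C to rt; used crude
Reagents that add atoms: none
Why: Dess–Martin oxidation is non-basic, so the α-alkynyl β-silyloxy aldehyde should neither epimerise at C7 nor eliminate.

Step 13
Reactants: 21 C8 aldehyde
Product: 22 cis-decalin C8,C9-diol (C5 mesylate; O6 SiEt3; C3 acetate)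
Conditions: SmI2 (3 equiv), THF, −78 °C, slow addition of 21; sat. aq. NH4Cl at −78 °C
Reagents that add atoms: none
Why: SmI2 pinacol cyclisation of a 1,6-keto aldehyde: C8 and C9 couple through a chair with the C5 mesylate and C7 alkynyl group equatorial and both oxygens on one trivalent samarium centre, which should give the cis diol and the cis ring fusion (the trans-fused chair needs three syn-axial groups), while the C1 end of the enone is out of reach (eight-membered ring).

Step 14
Reactants: 22 cis-decalin C8,C9-diol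
Product: 23 cis-decalin C9-hydroxy C5-mesylate with O8 SiMe2tBu and O6 SiEt3 (fragmentation precursor)
Conditions: t-BuMe2SiOTf (1.2 equiv), 2,6-lutidine, CH2Cl2, −78 °C
Reagents that add atoms: tert-butyldimethylsilyl trifluoromethanesulfonate, CC(C)(C)[Si](C)(C)OS(=O)(=O)C(F)(F)F
Why: The equatorial secondary C8 hydroxyl is silylated much faster than the tertiary C9 hydroxyl, and the bulky silyl group is chosen because it resists 1,2-migration to the neighbouring alkoxide in step 15.

Step 15
Reactants: 23 cis-decalin C9-hydroxy C5-mesylate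
Product: 25 Z,Z-cyclodeca-1(10),4-dien-9-one (3-OAc; 6-OSiEt3; 7-C≡CSiMe3; 8-OSiMe2tBu), via potassium C9 alkoxide 24 (not isolated)
Conditions: KN(SiMe3)2 (1.1 equiv), THF, −78 to 0 °C
Reagents that add atoms: none
Why: The amide base deprotonates only the free tertiary C9 hydroxyl, and the alkoxide pushes into the C4–C9 bond, which breaks in concert with loss of the C5 mesylate so that the C9 carbonyl and the C4=C5 π bond form together, the known Grob (Wharton-type) behaviour of decalin 1,3-diol monosulfonates. No ring bond is made: the ten-membered ring is the decalin perimeter left when the bond shared by rings A and B is cut, so there is no closure mode to control. No stereocentre is created (C4, C5 and C9 become trigonal); the alkene geometry follows from the anti-periplanar C9–C4–C5–O array in the ring B chair, where the C4–C3 bond stands at 60° and the C4 methyl at 180° to C5–C6, so C3 and C6 finish on the same side (Z), and the Z C1=C10 alkene is inherited from the carvone ring. The selectivity needed is fragmentation over oxetane closure, elimination, ring contraction and acyl or silyl transfer. It is secured because the only chair free of three syn-axial groups holds the mesylate equatorial and anti to C4–C9, C5 is neopentyl, C4 has no hydrogen, O6 and O8 are silylated, and O3 and O9 are both equatorial on ring A, too far apart to exchange the acetyl group. A hindered amide base in slight excess at low temperature should spare the acetate, the alkyne C–Si bond and the enolisable C8–H of the product.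

Step 16
Reactants: 25 Z,Z-cyclodecadien-9-one
Product: 26 6-hydroxy-7-ethynyl cyclodecadienone (8-OSiMe2tBu)
Conditions: Bu4NF/AcOH (1:1, 2.5 equiv), THF, 0 °C to rt
Reagents that add atoms: none
Why: Buffered fluoride cleaves the alkyne C–Si bond and the secondary triethylsilyl ether much faster than the hindered tert-butyldimethylsilyl ether, and the acetic acid protects the acetate and the enolisable ketone.

Step 17
Reactants: 26 6-hydroxy-7-ethynyl cyclodecadienone
Product: 27 9-oxo-8-silyloxy α-methylene 12,6-lactone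
Conditions: PdCl2 (10 mol %), SnCl2 (10 mol %), PPh3 (20 mol %), CO (8 atm), MeCN, 70 °C
Reagents that add atoms: carbon monoxide, [C-]#[O+]
Why: Palladium-catalysed cyclocarbonylation of a cis-2-ethynylcycloalkanol: an alkoxycarbonyl species on divalent palladium adds syn across the alkyne and protonolysis frees the α-methylene γ-lactone, a cycle that needs no zerovalent palladium and so should spare the allylic C3 acetate.

Step 18
Reactants: 27 9-oxo-8-silyloxy α-methylene lactone
Product: 28 8-hydroxy-9-oxo α-methylene lactone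
Conditions: HF·pyridine, pyridine, THF, 0 °C to rt
Reagents that add atoms: none
Why: Mildly acidic fluoride removes the last silyl ether without touching the methylene lactone, the acetate or the α-ketol.

Step 19
Reactants: 29 angelic acid
Product: 30 (Z)-2-methylbut-2-en-1-ol
Conditions: LiAlH4, Et2O, 0 °C
Reagents that add atoms: none
Why: Hydride reduction of the acid to the primary alcohol leaves the trisubstituted Z alkene in place.

Step 20
Reactants: 30 (Z)-2-methylbut-2-en-1-ol
Product: 31 [(2S,3R)-2,3-dimethyloxiran-2-yl]methanol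
Conditions: Ti(OiPr)4 (10 mol %), L-(+)-diethyl tartrate (12 mol %), t-BuOOH, 4 Å molecular sieves (zeolite NaA, NaAlSiO4), CH2Cl2, −20 °C
Reagents that add atoms: tert-butyl hydroperoxide, CC(C)(C)OO
Why: Sharpless asymmetric epoxidation, in which the natural tartrate turns Z-allylic alcohols into (2S,3R)-epoxy alcohols, setting both epoxide centres, and syn oxygen transfer keeps the two methyl groups trans.

Step 21
Reactants: 31 [(2S,3R)-2,3-dimethyloxiran-2-yl]methanol
Product: 32 (2R,3R)-2,3-dimethyloxirane-2-carboxylic acid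
Conditions: RuCl3 (2 mol %), NaIO4 (3 equiv), CCl4/MeCN/H2O, rt
Reagents that add atoms: water, O
Why: RuO4 generated in situ oxidises the primary alcohol through the aldehyde hydrate to the acid without opening the epoxide (the C2 descriptor changes only through ligand priorities).

Step 22
Reactants: 28 8-hydroxy-9-oxo α-methylene lactone; 32 (2R,3R)-2,3-dimethyloxirane-2-carboxylic acid
Product: 34 9-oxo 8-epoxyangelate, via 2,4,6-trichlorobenzoic mixed anhydride 33 (not isolated)
Conditions: 32, 2,4,6-Cl3C6H2COCl, Et3N, THF, rt; then 28, DMAP, toluene, rt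
Reagents that add atoms: none
Why: Yamaguchi esterification of the only free hydroxyl; the acid has no α-hydrogen and cannot epimerise.

Step 23
Reactants: 34 9-oxo 8-epoxyangelate
Product: 35 target, (3S,6R,7R,8S,9R)-3-acetoxy-9-hydroxy-8-[(2R,3R)-2,3-dimethyloxirane-2-carbonyloxy]germacra-1(10)Z,4Z,11(13)-trien-12,6-olide
Conditions: Zn(BH4)2, Et2O, −30 °C; neutral work-up
Reagents that add atoms: none
Why: Zn(BH4)2 reduces enones 1,2 and spares esters, epoxide and methylene lactone; zinc held between the C9 carbonyl and the C8 ester should keep O8 syn to O9 so that hydride enters from the ring periphery on the C8–H side, anti to C7 (Cram-chelate sense), giving the 8,9-anti 9R alcohol.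

Compound list
1 | but-2-yne-1,4-diol | OCC#CCO | starting material
2 | 4-(4-methoxybenzyloxy)but-2-yn-1-ol | OCC#CCOCc1ccc(OC)cc1 | intermediate
3 | (E)-4-(4-methoxybenzyloxy)but-2-en-1-ol | OC/C=C/COCc1ccc(OC)cc1 | intermediate
4 | [(2R,3R)-3-(4-methoxybenzyloxymethyl)oxiran-2-yl]methanol | OC[C@H]1O[C@@H]1COCc1ccc(OC)cc1 | intermediate
5 | trimethylsilylacetylene | C#C[Si](C)(C)C | starting material
6 | lithium (trimethylsilyl)acetylide (not isolated) | [Li]C#C[Si](C)(C)C | intermediate
7 | diethyl[(trimethylsilyl)ethynyl]alane (not isolated) | CC[Al](CC)C#C[Si](C)(C)C | intermediate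
8 | (2S,3S)-3-(4-methoxybenzyloxymethyl)-5-trimethylsilylpent-4-yne-1,2-diol | OC[C@@H](O)[C@@H](C#C[Si](C)(C)C)COCc1ccc(OC)cc1 | intermediate
9 | bis(triethylsilyl) ether of 8 | CC[Si](CC)(CC)OC[C@@H](O[Si](CC)(CC)CC)[C@@H](C#C[Si](C)(C)C)COCc1ccc(OC)cc1 | intermediate
10 | (2S,3S)-3-(4-methoxybenzyloxymethyl)-2-triethylsilyloxy-5-trimethylsilylpent-4-ynal | O=C[C@@H](O[Si](CC)(CC)CC)[C@@H](C#C[Si](C)(C)C)COCc1ccc(OC)cc1 | intermediate
11 | (S)-(+)-carvone | O=C1C[C@@H](C(C)=C)CC=C1C | starting material
12 | carvone α′ lithium enolate (not isolated) | [Li]OC1=C[C@@H](C(C)=C)CC=C1C | intermediate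
13 | (5S)-6-methylcarvone, trans epimer shown (epimer mixture used) | O=C1[C@H](C)[C@@H](C(C)=C)CC=C1C | intermediate
14 | 6-methylcarvone lithium enolate (not isolated) | [Li]OC1=C(C)[C@@H](C(C)=C)CC=C1C | intermediate
15 | C4–C5 aldol adduct (C5–OH, O6 SiEt3, O8 4-methoxybenzyl, C3 isopropenyl) | O=C1C(C)=CC[C@H](C(C)=C)[C@@]1(C)[C@@H](O)[C@@H](O[Si](CC)(CC)CC)[C@@H](C#C[Si](C)(C)C)COCc1ccc(OC)cc1 | intermediate
16 | C5 mesylate of 15 | O=C1C(C)=CC[C@H](C(C)=C)[C@@]1(C)[C@@H](OS(C)(=O)=O)[C@@H](O[Si](CC)(CC)CC)[C@@H](C#C[Si](C)(C)C)COCc1ccc(OC)cc1 | intermediate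
17 | C3 methoxy hydroperoxide (not isolated; epimers at the peroxy carbon) | O=C1C(C)=CC[C@H](C(C)(OC)OO)[C@@]1(C)[C@@H](OS(C)(=O)=O)[C@@H](O[Si](CC)(CC)CC)[C@@H](C#C[Si](C)(C)C)COCc1ccc(OC)cc1 | intermediate
18 | C3 peroxyacetate (not isolated) | O=C1C(C)=CC[C@H](C(C)(OC)OOC(C)=O)[C@@]1(C)[C@@H](OS(C)(=O)=O)[C@@H](O[Si](CC)(CC)CC)[C@@H](C#C[Si](C)(C)C)COCc1ccc(OC)cc1 | intermediate
19 | C3 acetate of the mesyloxy enone | O=C1C(C)=CC[C@H](OC(C)=O)[C@@]1(C)[C@@H](OS(C)(=O)=O)[C@@H](O[Si](CC)(CC)CC)[C@@H](C#C[Si](C)(C)C)COCc1ccc(OC)cc1 | intermediate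
20 | C8 primary alcohol | O=C1C(C)=CC[C@H](OC(C)=O)[C@@]1(C)[C@@H](OS(C)(=O)=O)[C@@H](O[Si](CC)(CC)CC)[C@@H](C#C[Si](C)(C)C)CO | intermediate
21 | C8 aldehyde (1,6-keto aldehyde) | O=C1C(C)=CC[C@H](OC(C)=O)[C@@]1(C)[C@@H](OS(C)(=O)=O)[C@@H](O[Si](CC)(CC)CC)[C@@H](C#C[Si](C)(C)C)C=O | intermediate
22 | cis-decalin C8,C9-diol | CC[Si](CC)(CC)O[C@@H]1[C@H](OS(C)(=O)=O)[C@]2(C)[C@@H](OC(C)=O)CC=C(C)[C@]2(O)[C@@H](O)[C@@H]1C#C[Si](C)(C)C | intermediate
23 | cis-decalin C9-hydroxy C5-mesylate, O8 SiMe2tBu, O6 SiEt3 (fragmentation precursor) | CC[Si](CC)(CC)O[C@@H]1[C@H](OS(C)(=O)=O)[C@]2(C)[C@@H](OC(C)=O)CC=C(C)[C@]2(O)[C@@H](O[Si](C)(C)C(C)(C)C)[C@@H]1C#C[Si](C)(C)C | intermediate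
24 | potassium C9 alkoxide of 23 (not isolated) | CC[Si](CC)(CC)O[C@@H]1[C@H](OS(C)(=O)=O)[C@]2(C)[C@@H](OC(C)=O)CC=C(C)[C@]2([O-])[C@@H](O[Si](C)(C)C(C)(C)C)[C@@H]1C#C[Si](C)(C)C.[K+] | intermediate
25 | Z,Z-cyclodeca-1(10),4-dien-9-one (3-OAc, 6-OSiEt3, 7-C≡CSiMe3, 8-OSiMe2tBu) | CC[Si](CC)(CC)O[C@@H]1/C=C(/C)[C@@H](OC(C)=O)C/C=C(/C)C(=O)[C@@H](O[Si](C)(C)C(C)(C)C)[C@@H]1C#C[Si](C)(C)C | intermediate
26 | 6-hydroxy-7-ethynyl cyclodecadienone | O[C@@H]1/C=C(/C)[C@@H](OC(C)=O)C/C=C(/C)C(=O)[C@@H](O[Si](C)(C)C(C)(C)C)[C@@H]1C#C | intermediate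
27 | 9-oxo-8-silyloxy α-methylene 12,6-lactone | C=C1C(=O)O[C@@H]2/C=C(/C)[C@@H](OC(C)=O)C/C=C(/C)C(=O)[C@@H](O[Si](C)(C)C(C)(C)C)[C@H]12 | intermediate
28 | 8-hydroxy-9-oxo α-methylene lactone | C=C1C(=O)O[C@@H]2/C=C(/C)[C@@H](OC(C)=O)C/C=C(/C)C(=O)[C@@H](O)[C@H]12 | intermediate
29 | angelic acid | C/C=C(/C)C(=O)O | starting material
30 | (Z)-2-methylbut-2-en-1-ol | C/C=C(/C)CO | intermediate
31 | [(2S,3R)-2,3-dimethyloxiran-2-yl]methanol | OC[C@]1(C)O[C@@H]1C | intermediate
32 | (2R,3R)-2,3-dimethyloxirane-2-carboxylic acid | OC(=O)[C@]1(C)O[C@@H]1C | intermediate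
33 | mixed anhydride of 32 with 2,4,6-trichlorobenzoic acid (not isolated) | O=C(OC(=O)[C@]1(C)O[C@@H]1C)c1c(Cl)cc(Cl)cc1Cl | intermediate
34 | 9-oxo 8-epoxyangelate | C=C1C(=O)O[C@@H]2/C=C(/C)[C@@H](OC(C)=O)C/C=C(/C)C(=O)[C@@H](OC(=O)[C@]3(C)O[C@@H]3C)[C@H]12 | intermediate
35 | CNP0299903.1 | C=C1C(=O)O[C@@H]2/C=C(/C)[C@@H](OC(C)=O)C/C=C(/C)[C@@H](O)[C@@H](OC(=O)[C@]3(C)O[C@@H]3C)[C@H]12 | target

Total step count: 23. Longest linear sequence: 19 steps (steps 1–6, 8–18, 22, 23).

Steps most likely to fail

Step 15 (key step). The acetyl group may move from O3 to the C9 alkoxide, or be lost, before the C4–C9 bond breaks, which would stall or divert the fragmentation. The fallback removes the ester first and puts it back afterwards. It sets out from 23: iBu2AlH (2.5 equiv), CH2Cl2, −78 °C cleaves the acetate to the C3,C9-diol mesylate F1. KN(SiMe3)2 (2.2 equiv), THF, −78 to 0 °C then fragments the dianion to the 3-hydroxy cyclodecadienone F2; only O9 can fragment, because the C3–C4 bond is gauche to the C5–O bond. Ac2O, pyridine, DMAP re-acetylates O3, and the route is rejoined at 25.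

Step 17. The hindered alkoxycarbonyl–palladium species may fail to add across the alkyne, or palladium reduced under CO to the zerovalent state may ionise the allylic C3 acetate. The fallback builds the lactone by a radical instead. It sets out from 26: PhSeC(O)Cl, pyridine, CH2Cl2, 0 °C gives the Se-phenyl selenocarbonate F3. Bu3SnH with catalytic AIBN in benzene at 80 °C (slow addition) generates the alkoxycarbonyl radical, which closes 5-exo-dig onto the alkyne; reduction of the vinyl radical gives the methylene lactone, and the route is rejoined at 27.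

Step 23. Hydride may enter through the non-chelated rotamer or from the inner face of the ring, so that facial selectivity is poor or reversed. The fallback sets C9 by displacement instead of by hydride delivery. It sets out from 34: if the reduction gives mainly the 9-epimeric alcohol F4, Mitsunobu reaction with HCO2H, PPh3 and iPrO2CN=NCO2iPr in toluene at 0 °C inverts C9 to the 9-formate F5. KHCO3 in MeOH at 0 °C removes the formyl group selectively, and the route is rejoined at 35.

Further compounds
F1 | step 15 | C3,C9-diol C5-mesylate cis-decalin | CC[Si](CC)(CC)O[C@@H]1[C@H](OS(C)(=O)=O)[C@]2(C)[C@@H](O)CC=C(C)[C@]2(O)[C@@H](O[Si](C)(C)C(C)(C)C)[C@@H]1C#C[Si](C)(C)C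
F2 | step 15 | 3-hydroxy Z,Z-cyclodecadien-9-one | CC[Si](CC)(CC)O[C@@H]1/C=C(/C)[C@@H](O)C/C=C(/C)C(=O)[C@@H](O[Si](C)(C)C(C)(C)C)[C@@H]1C#C[Si](C)(C)C
F3 | step 17 | O6 Se-phenyl selenocarbonate of 26 | O=C([Se]c1ccccc1)O[C@@H]1/C=C(/C)[C@@H](OC(C)=O)C/C=C(/C)C(=O)[C@@H](O[Si](C)(C)C(C)(C)C)[C@@H]1C#C
F4 | step 23 | 9-epimer of 35 | C=C1C(=O)O[C@@H]2/C=C(/C)[C@@H](OC(C)=O)C/C=C(/C)[C@H](O)[C@@H](OC(=O)[C@]3(C)O[C@@H]3C)[C@H]12
F5 | step 23 | 9-O-formate of 35 | C=C1C(=O)O[C@@H]2/C=C(/C)[C@@H](OC(C)=O)C/C=C(/C)[C@@H](OC=O)[C@@H](OC(=O)[C@]3(C)O[C@@H]3C)[C@H]12
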